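**Strategy**

Atom numbers follow the ent-kaurane skeleton (C1 acetoxy carbon, C4 gem-dimethyl carbon, C10 spiro carbon, C7 lactone carbonyl, C15 ketone). Ring A has a bare C2–C3 ethano bridge between oxygenated C1 and quaternary C4; the route exploits this by cutting C1–C2 and C3–C4: C4 is a tertiary radical from an isopropenyl group on C5, C1 an aldehyde on C10, and C2–C3 come from acrolein. One hydrogen-atom-transfer Giese addition/aldol annulation closes ring A on a butyrolactone that holds C5 and C10 and stores C9 as its carbonyl. Rhodium catalysis sets C5; substrate control relays the rest. An ester-tethered Diels–Alder reaction and a vinyl radical cyclization finish rings C and D.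

Key step: step 5

Remark: (S)-BINAP is assumed to give the (S)-lactone 3, as it does with cyclic enones; if the sense proves opposite, the antipodal ligand is used. Acid 23 is made in steps 11–13.

**Route**

Step 1
Reactants: 1 2(5H)-furanone; 2 potassium trifluoro(prop-1-en-2-yl)borate
Product: 3 (S)-4-(prop-1-en-2-yl)dihydrofuran-2(3H)-one
Conditions: [Rh(cod)2]PF6 (3 mol%), (S)-BINAP, toluene/H2O, 105 °C
Reagents that add atoms: none
Why: Hayashi–Miyaura asymmetric conjugate addition; the BINAP-bound alkenylrhodium species adds to one enantioface of the butenolide, which sets C5, the only stereocenter made by catalysis.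

Step 2
Reactants: 3 (S)-4-(prop-1-en-2-yl)dihydrofuran-2(3H)-one; 4 (triisopropylsiloxy)methyl chloride
Product: 5 trans-3-[(triisopropylsilyloxy)methyl]-4-isopropenyl-γ-butyrolactone
Conditions: LiN(i-Pr)2, THF, −78 °C; then 4, −78 → −40 °C
Reagents that add atoms: none
Why: C-alkylation of the lactone enolate with a chloromethyl ether anti to the β-isopropenyl group; the new carbon is C20.

Step 3
Reactants: 5 trans-3-[(triisopropylsilyloxy)methyl]-4-isopropenyl-γ-butyrolactone
Product: 6 3-(hydroxymethyl)-3-[(triisopropylsilyloxy)methyl]-4-isopropenyl-γ-butyrolactone (CH2OH trans, CH2OSi cis to isopropenyl)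
Conditions: LiN(i-Pr)2, THF, −78 °C; CH2O (gas), −78 °C; AcOH, −78 °C
Reagents that add atoms: formaldehyde, C=O
Why: Aldol addition of the tetrasubstituted enolate to formaldehyde, again anti to the isopropenyl group, makes C10 quaternary with C1 trans and C20 cis to the isopropenyl group; the cold quench is meant to forestall β-elimination and silyl migration.

Step 4
Reactants: 6 hydroxymethyl lactone
Product: 7 3-formyl-3-[(triisopropylsilyloxy)methyl]-4-isopropenyl-γ-butyrolactone (CHO trans to isopropenyl)
Conditions: Dess–Martin periodinane, NaHCO3, CH2Cl2, 0 → 23 °C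
Reagents that add atoms: none
Why: Dess–Martin oxidation of the neopentyl alcohol to a non-enolisable aldehyde, so C10 cannot epimerise.

Step 5
Reactants: 7 formyl lactone; 8 acrolein
Product: 10 trans-fused bicyclic lactone with ring A closed (C1 hydroxyl, C2 formyl, C4 gem-dimethyl), via iron enolate 9 (not isolated)
Conditions: Fe(acac)3 (30 mol%), PhSiH3, 8 (5 equiv), EtOH/(CH2OH)2, 0 → 23 °C
Reagents that add atoms: none
Why: An iron hydride formed from Fe(acac)3 and PhSiH3 transfers a hydrogen atom to the isopropenyl CH2 of 7 (Mukaiyama-type HAT), the tertiary C4 radical adds to acrolein (Giese addition, C3–C4 bond), and the α-formyl radical is reduced by divalent iron to the iron enolate 9, which closes onto the C1 aldehyde (intramolecular aldol, C1–C2 bond). The closest known reaction type is the HAT-initiated radical–polar crossover annulation of alkenyl carbonyl compounds with enals. Ring A closes as a 6-(enolexo)-exo-trig aldol onto the trans-disposed formyl group, giving a trans-fused bicyclic lactone. C4 is not stereogenic; C1 and C2 are expected mainly diequatorial (chair transition state, reversible aldol) but neither is relied on, because step 6 removes the C2 formyl carbon and step 7 resets C1. The step therefore needs only chemoselectivity: the 1,1-disubstituted alkene is the sole HAT acceptor, the aldehyde on quaternary C10 cannot enolise, and excess acrolein with the pre-organised lactone should let aldol closure outrun protonation of the enolate.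

Step 6
Reactants: 10 bicyclic hydroxy aldehyde
Product: 12 trans-fused bicyclic keto lactone (C1 ketone, C2 methylene), via keto acid 11 (not isolated)
Conditions: CrO3, H2SO4, acetone/H2O, 0 °C; then 40 °C
Reagents that add atoms: none
Why: Jones oxidation takes the aldehyde to the acid and the carbinol to the ketone, and the β-keto acid decarboxylates on warming, which removes the activating formyl carbon and leaves C2 as CH2.

Step 7
Reactants: 12 bicyclic keto lactone
Product: 13 bicyclic lactol with C1 hydroxyl equatorial, cis to C20 (anomers at C9)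
Conditions: i-Bu2AlH (3.5 equiv), CH2Cl2, −78 °C; aq. potassium sodium tartrate
Reagents that add atoms: none
Why: Aluminium hydride reduction of lactone to lactol and of ketone to alcohol; hydride adds to C1 anti to the axial C20 arm on the neighbouring quaternary C10 (axial attack), which should give the equatorial alcohol cis to C20 as in the target.

Step 8
Reactants: 13 lactol; 14 allyltriphenylphosphonium bromide
Product: 16 (E)-buta-1,3-dienyl diol (free C1 and C6 hydroxyls, C20 silyl ether), via (Z)-diene 15 (not isolated)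
Conditions: 14, n-BuLi, THF, −78 → 0 °C; then I2 (cat.), hν, CH2Cl2, 23 °C
Reagents that add atoms: none
Why: Wittig olefination of the lactol through its open hydroxy aldehyde turns C9 into a diene terminus and frees the C6 hydroxyl; iodine equilibrates the E/Z mixture to the (E)-diene, and lithium counter-ions at low temperature are chosen to keep the β-alkoxy aldehyde from retro-aldol cleavage.

Step 9
Reactants: 16 (E)-dienyl diol
Product: 17 (E)-dienyl diacetate (C1 and C6 acetates)
Conditions: Ac2O, DMAP, pyridine, CH2Cl2, 23 °C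
Reagents that add atoms: acetic anhydride, CC(=O)OC(C)=O
Why: DMAP-catalysed acylation installs both acetates of the target in one operation.

Step 10
Reactants: 17 dienyl diacetate
Product: 18 dienyl diacetate with free C20 hydroxyl
Conditions: HF·pyridine, pyridine, THF, 0 → 23 °C
Reagents that add atoms: none
Why: Fluoride desilylation under acidic buffering, chosen to avoid 1,3-acetyl migration from O1 to the freed O20.

Step 11
Reactants: 19 triethyl phosphonoacetate; 20 2,3-dibromopropene
Product: 21 ethyl 4-bromo-2-(diethoxyphosphoryl)pent-4-enoate (racemic)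
Conditions: NaH, THF, 0 °C; then 20, 0 → 23 °C
Reagents that add atoms: none
Why: Alkylation of the stabilised phosphonate carbanion at the allylic bromide; the vinylic bromide is inert to substitution.

Step 12
Reactants: 21 alkylated phosphonate
Product: 22 ethyl 4-bromo-2-methylenepent-4-enoate
Conditions: aq. CH2O, K2CO3, H2O, 23 °C
Reagents that add atoms: formaldehyde, C=O
Why: Horner–Wadsworth–Emmons methylenation with formaldehyde gives the 2-substituted acrylate; this CH2 is C14.

Step 13
Reactants: 22 ethyl 4-bromo-2-methylenepent-4-enoate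
Product: 23 4-bromo-2-methylenepent-4-enoic acid
Conditions: LiOH, THF/H2O, 23 °C; then aq. HCl
Reagents that add atoms: lithium hydroxide, [Li+].[OH-]
Why: Ester saponification; the vinyl bromide and acrylate are stable to cold hydroxide.

Step 14
Reactants: 18 C20 alcohol; 23 4-bromo-2-methylenepent-4-enoic acid
Product: 24 dienyl 2-(2-bromoallyl)acrylate (ester on O20)
Conditions: DCC, DMAP (cat.), CH2Cl2, 0 °C
Reagents that add atoms: none
Why: Steglich esterification of the neopentyl alcohol, run cold and short so that acylation outpaces acetyl migration.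

Step 15
Reactants: 24 triene ester
Product: 25 tricyclic cycloadduct (spiro δ-lactone cis-fused to a cyclohexene, C11=C12, with a 2-bromoallyl group on C8 cis to H9)
Conditions: toluene (0.01 M), BHT, sealed tube, 180 °C
Reagents that add atoms: none
Why: Thermal intramolecular Diels–Alder reaction of the (E)-dienyl acrylate with the tether carbonyl endo forms C8–C9 and C13–C14 suprafacially, so C8 and C9 are set together as a cis-fused lactone, whereas the diene face relative to C10 is only weakly biased and the isomer with the target's C9 configuration has to be separated from its facial isomer.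

Step 16
Reactants: 25 cycloadduct
Product: 26 11,12-epoxide, oxygen syn to H9
Conditions: 3-chloroperbenzoic acid, NaHCO3, CH2Cl2, 0 °C
Reagents that add atoms: 3-chloroperbenzoic acid, OOC(=O)c1cccc(Cl)c1
Why: Prilezhaev epoxidation of the only electron-rich alkene from the face opposite the allylic C9–C10 bond and the lactone, which sets the C11 oxygen; the bromoalkene is too electron-poor to react.

Step 17
Reactants: 26 epoxide
Product: 29 allylic alcohol (C11 hydroxyl, C12=C13), via hydroxy selenide 27 (not isolated), via selenoxide 28 (not isolated)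
Conditions: PhSeSePh, NaBH4, EtOH, 0 → 23 °C; then H2O2, THF, 0 → 23 °C
Reagents that add atoms: none
Why: Selenolate opening of the epoxide at C12, the carbon remote from the congested C9, followed by selenoxide syn-elimination away from the carbinol transposes the epoxide into the allylic alcohol with the C11 configuration retained.

Step 18
Reactants: 29 allylic alcohol
Product: 30 tetracyclic 16-methylene compound (ring D closed, C15 methylene, C11 hydroxyl)
Conditions: Bu3SnH (slow addition), AIBN, benzene, 80 °C
Reagents that add atoms: none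
Why: Tin-mediated vinyl radical 5-exo-trig cyclization; the radical is tethered on the upper face of C8 and can reach C13 only on that face, which sets C13 and delivers the exocyclic methylene directly.

Step 19
Reactants: 30 16-methylene tetracycle
Product: 31 15-hydroxy compound (either C15 epimer)
Conditions: SeO2 (cat.), t-BuOOH, CH2Cl2, 23 °C
Reagents that add atoms: tert-butyl hydroperoxide, CC(C)(C)OO
Why: Riley allylic oxidation (ene reaction then 2,3-shift) at C15, the only allylic methylene; its configuration is irrelevant.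

Step 20
Reactants: 31 allylic alcohol
Product: 32 Rabdosin B
Conditions: MnO2, CH2Cl2, 23 °C
Reagents that add atoms: none
Why: MnO2 oxidises only the allylic C15 alcohol to the enone and leaves the non-allylic C11 hydroxyl.

**Compound list**

1 | 2(5H)-furanone | O=C1OCC=C1 | starting material
2 | potassium trifluoro(prop-1-en-2-yl)borate | [K+].C=C(C)[B-](F)(F)F | starting material
3 | (S)-4-(prop-1-en-2-yl)dihydrofuran-2(3H)-one | O=C1C[C@@H](C(C)=C)CO1 | intermediate
4 | (triisopropylsiloxy)methyl chloride | ClCO[Si](C(C)C)(C(C)C)C(C)C | starting material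
5 | trans-3-[(triisopropylsilyloxy)methyl]-4-isopropenyl-γ-butyrolactone | O=C1[C@H](CO[Si](C(C)C)(C(C)C)C(C)C)[C@@H](C(C)=C)CO1 | intermediate
6 | 3-(hydroxymethyl)-3-[(triisopropylsilyloxy)methyl]-4-isopropenyl-γ-butyrolactone, CH2OH trans to isopropenyl | O=C1[C@@](CO)(CO[Si](C(C)C)(C(C)C)C(C)C)[C@@H](C(C)=C)CO1 | intermediate
7 | 3-formyl-3-[(triisopropylsilyloxy)methyl]-4-isopropenyl-γ-butyrolactone, CHO trans to isopropenyl | O=C1[C@@](C=O)(CO[Si](C(C)C)(C(C)C)C(C)C)[C@@H](C(C)=C)CO1 | intermediate
8 | acrolein | C=CC=O | starting material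
9 | iron enolate of the Giese adduct (drawn as the free enol) | O=C1[C@@](C=O)(CO[Si](C(C)C)(C(C)C)C(C)C)[C@@H](C(C)(C)CC=CO)CO1 | intermediate (not isolated)
10 | trans-fused bicyclic lactone, ring A with C1 hydroxyl and C2 formyl (drawn diequatorial) | O=C1OC[C@H]2[C@@]1(CO[Si](C(C)C)(C(C)C)C(C)C)[C@@H](O)[C@H](C=O)CC2(C)C | intermediate
11 | β-keto acid (C1 ketone, C2 carboxyl; C2 labile) | O=C1OC[C@H]2[C@@]1(CO[Si](C(C)C)(C(C)C)C(C)C)C(=O)C(C(=O)O)CC2(C)C | intermediate (not isolated)
12 | trans-fused bicyclic keto lactone (C1 ketone) | O=C1OC[C@H]2[C@@]1(CO[Si](C(C)C)(C(C)C)C(C)C)C(=O)CCC2(C)C | intermediate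
13 | bicyclic lactol, C1 hydroxyl cis to C20 | OC1OC[C@H]2[C@@]1(CO[Si](C(C)C)(C(C)C)C(C)C)[C@@H](O)CCC2(C)C | intermediate
14 | allyltriphenylphosphonium bromide | C=CC[P+](c1ccccc1)(c1ccccc1)c1ccccc1.[Br-] | starting material
15 | (Z)-buta-1,3-dienyl diol | C=C/C=C\[C@]1(CO[Si](C(C)C)(C(C)C)C(C)C)[C@@H](O)CCC(C)(C)[C@H]1CO | intermediate (not isolated)
16 | (E)-buta-1,3-dienyl diol | C=C/C=C/[C@]1(CO[Si](C(C)C)(C(C)C)C(C)C)[C@@H](O)CCC(C)(C)[C@H]1CO | intermediate
17 | (E)-dienyl diacetate, C20 silyl ether | C=C/C=C/[C@]1(CO[Si](C(C)C)(C(C)C)C(C)C)[C@@H](OC(C)=O)CCC(C)(C)[C@H]1COC(C)=O | intermediate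
18 | (E)-dienyl diacetate, free C20 hydroxyl | C=C/C=C/[C@]1(CO)[C@@H](OC(C)=O)CCC(C)(C)[C@H]1COC(C)=O | intermediate
19 | triethyl phosphonoacetate | CCOC(=O)CP(=O)(OCC)OCC | starting material
20 | 2,3-dibromopropene | C=C(Br)CBr | starting material
21 | ethyl 4-bromo-2-(diethoxyphosphoryl)pent-4-enoate (racemic) | CCOC(=O)C(CC(Br)=C)P(=O)(OCC)OCC | intermediate
22 | ethyl 4-bromo-2-methylenepent-4-enoate | CCOC(=O)C(=C)CC(Br)=C | intermediate
23 | 4-bromo-2-methylenepent-4-enoic acid | OC(=O)C(=C)CC(Br)=C | intermediate
24 | triene ester (O20 2-(2-bromoallyl)acrylate) | C=C/C=C/[C@]1(COC(=O)C(=C)CC(Br)=C)[C@@H](OC(C)=O)CCC(C)(C)[C@H]1COC(C)=O | intermediate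
25 | cycloadduct: spiro δ-lactone cis-fused to cyclohexene, 2-bromoallyl on C8 | C=C(Br)C[C@]12CCC=C[C@H]1[C@]1(COC2=O)[C@@H](OC(C)=O)CCC(C)(C)[C@H]1COC(C)=O | intermediate
26 | 11,12-epoxide, oxygen syn to H9 | C=C(Br)C[C@]12CC[C@@H]3O[C@@H]3[C@H]1[C@]1(COC2=O)[C@@H](OC(C)=O)CCC(C)(C)[C@H]1COC(C)=O | intermediate
27 | 11-hydroxy-12-phenylselanyl compound (trans) | C=C(Br)C[C@]12CC[C@@H]([Se]c3ccccc3)[C@H](O)[C@H]1[C@]1(COC2=O)[C@@H](OC(C)=O)CCC(C)(C)[C@H]1COC(C)=O | intermediate (not isolated)
28 | corresponding selenoxide | C=C(Br)C[C@]12CC[C@@H]([Se](=O)c3ccccc3)[C@H](O)[C@H]1[C@]1(COC2=O)[C@@H](OC(C)=O)CCC(C)(C)[C@H]1COC(C)=O | intermediate (not isolated)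
29 | allylic alcohol (C11 hydroxyl, C12=C13) | C=C(Br)C[C@]12CC=C[C@H](O)[C@H]1[C@]1(COC2=O)[C@@H](OC(C)=O)CCC(C)(C)[C@H]1COC(C)=O | intermediate
30 | 15-deoxo Rabdosin B (C15 methylene) | C=C1C[C@]23C[C@H]1C[C@H](O)[C@H]2[C@]1(COC3=O)[C@@H](OC(C)=O)CCC(C)(C)[C@H]1COC(C)=O | intermediate
31 | 15-hydroxy compound (C15 undefined) | C=C1C(O)[C@]23C[C@H]1C[C@H](O)[C@H]2[C@]1(COC3=O)[C@@H](OC(C)=O)CCC(C)(C)[C@H]1COC(C)=O | intermediate
32 | Rabdosin B | C=C1C(=O)[C@]23C[C@H]1C[C@H](O)[C@H]2[C@]1(COC3=O)[C@@H](OC(C)=O)CCC(C)(C)[C@H]1COC(C)=O | target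

**Step count**

Total steps: 20. Longest linear sequence: 17 (steps 1–10 and 14–20).

**Steps most likely to fail**

1. Step 15: poor facial selectivity of the cycloaddition relative to C10 (C8 bonding on the C1 side of the spiro carbon), or exo closure to a trans-fused lactone. The fallback moves the tether from O20 to O1, where the dienophile must approach the diene face anti to the bulky C5 arm with C20 outside, which is the target's C8/C9 configuration. It sets out from 16. Selective acetylation of the primary C6 hydroxyl (AcCl, 2,4,6-collidine, CH2Cl2, −78 °C) should give monoacetate F1. Yamaguchi esterification of the C1 hydroxyl with acid 23 gives dienyl ester F2. Heating (toluene, BHT, 170 °C) gives the O1-bridged δ-lactone cycloadduct F3. LiOH (THF/MeOH/H2O, 60 °C) opens the lactone and removes the acetate to give dihydroxy acid F4, which is methylated in the same flask (MeI, K2CO3, DMF) to methyl ester F5. Ac2O/DMAP gives diacetate F6. HF·pyridine frees the C20 hydroxyl (hydroxy ester F7), and camphorsulfonic acid in warm toluene closes the target's δ-lactone with loss of methanol, coming back to the route at 25.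

2. Step 5: protonation of the iron enolate before it closes onto the trans-disposed aldehyde, leaving an open-chain Giese adduct, or loss of acrolein to oligomerisation. The fallback forms the two bonds in separate steps with an ester acceptor. It sets out from 7. HAT-initiated reductive coupling with methyl acrylate (Fe(acac)3, PhSiH3, EtOH/(CH2OH)2) gives ester aldehyde F8. LiN(SiMe3)2 (THF, −78 °C) closes ring A by intramolecular ester aldol to β-hydroxy ester F9. Dess–Martin oxidation gives β-keto ester F10. Krapcho demethoxycarbonylation (LiCl, wet DMSO, 140 °C) comes back to the route at 12.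

3. Step 17: opening of the epoxide at C11 instead of C12, or cleavage of the acetates by selenolate and borohydride. The fallback avoids the epoxide altogether. It sets out from 25. A Schenck ene reaction (O2, tetraphenylporphyrin, hν, CH2Cl2, 0 °C) should add singlet oxygen to C11 on the face anti to C10 with abstraction of H13 and shift of the double bond to C12=C13, giving allylic hydroperoxide F11. PPh3 reduces it, coming back to the route at 29.

**Further compounds**

F1 | step 15 | (E)-dienyl C6 monoacetate, free C1 hydroxyl | C=C/C=C/[C@]1(CO[Si](C(C)C)(C(C)C)C(C)C)[C@@H](O)CCC(C)(C)[C@H]1COC(C)=O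
F2 | step 15 | (E)-dienyl O1 2-(2-bromoallyl)acrylate | C=C/C=C/[C@]1(CO[Si](C(C)C)(C(C)C)C(C)C)[C@@H](OC(=O)C(=C)CC(Br)=C)CCC(C)(C)[C@H]1COC(C)=O
F3 | step 15 | O1-bridged δ-lactone cycloadduct | C=C(Br)C[C@]12CCC=C[C@H]1[C@@]1(CO[Si](C(C)C)(C(C)C)C(C)C)[C@H](COC(C)=O)C(C)(C)CC[C@@H]1OC2=O
F4 | step 15 | dihydroxy acid | OC(=O)[C@@]1(CC(Br)=C)CCC=C[C@H]1[C@]1(CO[Si](C(C)C)(C(C)C)C(C)C)[C@@H](O)CCC(C)(C)[C@H]1CO
F5 | step 15 | dihydroxy methyl ester | COC(=O)[C@@]1(CC(Br)=C)CCC=C[C@H]1[C@]1(CO[Si](C(C)C)(C(C)C)C(C)C)[C@@H](O)CCC(C)(C)[C@H]1CO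
F6 | step 15 | diacetoxy methyl ester, C20 silyl ether | COC(=O)[C@@]1(CC(Br)=C)CCC=C[C@H]1[C@]1(CO[Si](C(C)C)(C(C)C)C(C)C)[C@@H](OC(C)=O)CCC(C)(C)[C@H]1COC(C)=O
F7 | step 15 | diacetoxy methyl ester, free C20 hydroxyl | COC(=O)[C@@]1(CC(Br)=C)CCC=C[C@H]1[C@]1(CO)[C@@H](OC(C)=O)CCC(C)(C)[C@H]1COC(C)=O
F8 | step 5 | Giese adduct ester aldehyde | O=C1[C@@](C=O)(CO[Si](C(C)C)(C(C)C)C(C)C)[C@@H](C(C)(C)CCC(=O)OC)CO1
F9 | step 5 | bicyclic β-hydroxy ester (C1, C2 undefined) | O=C1OC[C@H]2[C@@]1(CO[Si](C(C)C)(C(C)C)C(C)C)C(O)C(C(=O)OC)CC2(C)C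
F10 | step 5 | bicyclic β-keto ester | O=C1OC[C@H]2[C@@]1(CO[Si](C(C)C)(C(C)C)C(C)C)C(=O)C(C(=O)OC)CC2(C)C
F11 | step 17 | C11 allylic hydroperoxide | C=C(Br)C[C@]12CC=C[C@H](OO)[C@H]1[C@]1(COC2=O)[C@@H](OC(C)=O)CCC(C)(C)[C@H]1COC(C)=O
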